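Rings A and E differ from the aromatic rings B, C and D at a single ring carbon each: the sp3 C(CH3)2 centre that sits between a ring C=O and an enolic C–OH. The route therefore disconnects only the second methyl group of each of these two carbons. The precursor is an all-aromatic chain of five butyrylphloroglucinol rings joined by four CH2 bridges, whose end rings carry one C-methyl group; it is assembled from two monomer types by aminomethylation and quinone-methide coupling. In the last operation NaOMe and iodomethane C-methylate both methyl-bearing end-ring carbons, forming the two quaternary C–CH3 bonds and dearomatising rings A and E to the enolised acylcyclohexadienone form of the target.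

Key step: step 6

Assumption: the rings are lettered A to E along the chain. All fifteen hydroxyl groups are carried free, because the couplings and the final C-methylation both run through the phenoxides and masking only the inner rings would cost more operations than it could save. Keto/enol tautomers are drawn as in the target SMILES.

Step 1
Reactants: 1 2-methylbenzene-1,3,5-triol; 2 butanoyl chloride
Product: 3 1-(2,4,6-trihydroxy-3-methylphenyl)butan-1-one
Conditions: AlCl3 (3.5 equiv), CH2Cl2/MeNO2, 0 °C → 40 °C; then ice/1 M HCl
Reagents that add atoms: butanoyl chloride, CCCC(=O)Cl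
Why: Friedel–Crafts C-acylation of the strongly activated triol at one of its two equivalent free ring carbons, where the first acyl group deactivates the ring against a second one and any aryl ester formed first should be carried on to the ketone by Fries rearrangement under AlCl3.

Step 2
Reactants: 3 1-(2,4,6-trihydroxy-3-methylphenyl)butan-1-one; 4 formaldehyde; 5 dimethylamine
Product: 6 1-[3-[(dimethylamino)methyl]-2,4,6-trihydroxy-5-methylphenyl]butan-1-one
Conditions: 37% aq. CH2O (1.1 equiv), 40% aq. Me2NH (1.2 equiv), EtOH, 0 °C → rt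
Reagents that add atoms: formaldehyde, C=O; dimethylamine, CNC
Why: Phenolic Mannich aminomethylation, in which the iminium ion can attack only C5, the single unsubstituted ring carbon of 3, so that one regioisomer is expected.

Step 3
Reactants: 6 1-[3-[(dimethylamino)methyl]-2,4,6-trihydroxy-5-methylphenyl]butan-1-one; 7 1-(2,4,6-trihydroxyphenyl)butan-1-one
Product: 9 1-[3-[(3-butanoyl-2,4,6-trihydroxyphenyl)methyl]-2,4,6-trihydroxy-5-methylphenyl]butan-1-one (dimer A–B), via ring A quinone methide 8 (not isolated)
Conditions: 7 (6 equiv), 1,4-dioxane, 80 °C, argon stream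
Reagents that add atoms: none
Why: Elimination–addition coupling of a phenolic Mannich base, in which thermal loss of dimethylamine gives o-quinone methide 8 and a free ring carbon of 7 adds to it in a Michael reaction, the large excess of 7 keeping dimer 9 from being alkylated at its remaining free carbon.

Step 4
Reactants: 7 1-(2,4,6-trihydroxyphenyl)butan-1-one; 4 formaldehyde; 5 dimethylamine
Product: 10 1-[3,5-bis[(dimethylamino)methyl]-2,4,6-trihydroxyphenyl]butan-1-one
Conditions: 37% aq. CH2O (2.3 equiv), 40% aq. Me2NH (2.5 equiv), premixed, EtOH, 7 added at 0 °C → rt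
Reagents that add atoms: formaldehyde, C=O; dimethylamine, CNC
Why: Twofold phenolic Mannich reaction at the two equivalent free ring carbons of 7, run by adding 7 to a slight excess of the premixed reagents so that no unreacted ring carbon is left to condense with the product.

Step 5
Reactants: 10 1-[3,5-bis[(dimethylamino)methyl]-2,4,6-trihydroxyphenyl]butan-1-one; 9 dimer A–B
Product: 14 all-aromatic pentamer A–B–C–D–E (five butyrylphloroglucinol rings joined by four CH2 bridges; rings A and E carry one C-methyl group), via ring C quinone methide 11 (not isolated), via mono-coupled Mannich base 12 (not isolated), via second quinone methide 13 (not isolated)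
Conditions: 9 (2.2 equiv), 1,4-dioxane, 80 °C, argon stream
Reagents that add atoms: none
Why: Two successive elimination–Michael additions of the step 3 type, in which ring C releases dimethylamine twice and each quinone methide is captured by the only unsubstituted ring carbon of dimer 9, so that the chain can grow in one way only.

Step 6
Reactants: 14 all-aromatic pentamer A–B–C–D–E; 15 iodomethane
Product: 17 pentaalbaspidin BBBBB (target), via mono-dearomatised pentamer 16 (not isolated)
Conditions: NaOMe (12 equiv), MeI (2.3 equiv, in portions), degassed MeOH, argon, 0 °C → rt; then cold 1 M HCl, crystallisation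
Reagents that add atoms: iodomethane, CI
Why: NaOMe converts 14 into its polyphenoxide, and each end ring, acting as an ambident enolate, attacks iodomethane in an SN2 reaction through the ring carbon that already carries CH3, so that this carbon becomes the quaternary C(CH3)2 centre and the ring is locked as the cross-conjugated enolised triketone; the second end ring reacts in the same way by way of 16. The closest known reaction is the NaOMe/MeI dearomatising C-methylation of C-methyl acylphloroglucinols to acylfilicinic acids. No ring is closed and no stereocentre arises, since the new sp3 carbon bears two identical methyl groups. C- over O-alkylation is expected from the soft iodide electrophile and from the hydrogen-bonding methanol medium, which shields the phenoxide oxygens. Attack at rings A and E and not at rings B, C and D should follow from sterics, since every inner-ring carbon carries an acyl or arylmethyl group while the reacting end-ring carbon carries the smallest substituent present, and each dearomatised ring then rests as a delocalised, weakly nucleophilic vinylogous carboxylate. Iodomethane is held near two equivalents and the temperature low, to hold back a further methylation at a bridge-bearing carbon and base-induced migration of the CH2 bridges.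

Compound list
1 | 2-methylbenzene-1,3,5-triol | Cc1c(O)cc(O)cc1O | starting material
2 | butanoyl chloride | CCCC(=O)Cl | starting material
3 | 1-(2,4,6-trihydroxy-3-methylphenyl)butan-1-one | CCCC(=O)c1c(O)cc(O)c(C)c1O | intermediate
4 | formaldehyde | C=O | starting material
5 | dimethylamine | CNC | starting material
6 | 1-[3-[(dimethylamino)methyl]-2,4,6-trihydroxy-5-methylphenyl]butan-1-one | CCCC(=O)c1c(O)c(C)c(O)c(CN(C)C)c1O | intermediate
7 | 1-(2,4,6-trihydroxyphenyl)butan-1-one | CCCC(=O)c1c(O)cc(O)cc1O | starting material
8 | 2-butanoyl-3,5-dihydroxy-4-methyl-6-methylidenecyclohexa-2,4-dien-1-one (ring A quinone methide) | CCCC(=O)C1=C(O)C(C)=C(O)C(=C)C1=O | intermediate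
9 | 1-[3-[(3-butanoyl-2,4,6-trihydroxyphenyl)methyl]-2,4,6-trihydroxy-5-methylphenyl]butan-1-one (dimer A–B) | CCCC(=O)c1c(O)c(C)c(O)c(Cc2c(O)cc(O)c(C(=O)CCC)c2O)c1O | intermediate
10 | 1-[3,5-bis[(dimethylamino)methyl]-2,4,6-trihydroxyphenyl]butan-1-one | CCCC(=O)c1c(O)c(CN(C)C)c(O)c(CN(C)C)c1O | intermediate
11 | 2-butanoyl-4-[(dimethylamino)methyl]-3,5-dihydroxy-6-methylidenecyclohexa-2,4-dien-1-one (ring C quinone methide) | CCCC(=O)C1=C(O)C(CN(C)C)=C(O)C(=C)C1=O | intermediate
12 | three-ring Mannich base A–B–C: ring C of 10 with one CH2NMe2 arm replaced by a CH2 bridge to the free ring carbon of dimer 9, the other arm kept | CCCC(=O)c1c(O)c(CN(C)C)c(O)c(Cc2c(O)c(Cc3c(O)c(C)c(O)c(C(=O)CCC)c3O)c(O)c(C(=O)CCC)c2O)c1O | intermediate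
13 | quinone methide of 12: ring C as 6-methylidenecyclohexa-2,4-dien-1-one, still bridged to rings B and A | CCCC(=O)C1=C(O)C(Cc2c(O)c(Cc3c(O)c(C)c(O)c(C(=O)CCC)c3O)c(O)c(C(=O)CCC)c2O)=C(O)C(=C)C1=O | intermediate
14 | all-aromatic pentamer A–B–C–D–E: three inner 3,5-bridged butyrylphloroglucinol rings and two end 3-methyl-butyrylphloroglucinol rings bridged at C5 | CCCC(=O)c1c(O)c(C)c(O)c(Cc2c(O)c(Cc3c(O)c(Cc4c(O)c(Cc5c(O)c(C)c(O)c(C(=O)CCC)c5O)c(O)c(C(=O)CCC)c4O)c(O)c(C(=O)CCC)c3O)c(O)c(C(=O)CCC)c2O)c1O | intermediate
15 | iodomethane | CI | starting material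
16 | mono-dearomatised pentamer: ring A as the gem-dimethyl enolised triketone, ring E still the aromatic C-methyl ring | CCCC(=O)C1=C(O)C(Cc2c(O)c(Cc3c(O)c(Cc4c(O)c(Cc5c(O)c(C)c(O)c(C(=O)CCC)c5O)c(O)c(C(=O)CCC)c4O)c(O)c(C(=O)CCC)c3O)c(O)c(C(=O)CCC)c2O)=C(O)C(C)(C)C1=O | intermediate
17 | pentaalbaspidin BBBBB | CCCC(=O)C1=C(O)C(Cc2c(O)c(Cc3c(O)c(Cc4c(O)c(CC5=C(O)C(C)(C)C(=O)C(C(=O)CCC)=C5O)c(O)c(C(=O)CCC)c4O)c(O)c(C(=O)CCC)c3O)c(O)c(C(=O)CCC)c2O)=C(O)C(C)(C)C1=O | target

Total step count: 6
Longest linear sequence: 5 steps (steps 1, 2, 3, 5, 6); step 4 is a one-step side branch.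

Steps most likely to fail

Step 6. Methylation may also take place at bridge-bearing ring carbons or at oxygen, and the methoxide medium may let the CH2 bridges fragment and recombine, which would scramble the chain length. The fallback moves the dearomatisation to the monomer, where the site and the stoichiometry are unambiguous. It sets out from 3 and comes back at 17. Compound 3 is C-methylated with NaOMe and iodomethane in methanol to give 2-butanoyl-3,5-dihydroxy-6,6-dimethylcyclohexa-2,4-dien-1-one (butyrylfilicinic acid) F1, which is separated through its higher acidity. Mannich reaction with formaldehyde and dimethylamine at its only free ring carbon gives the aminomethyl compound F2. Warming F2 in dioxane with an excess of 7 releases dimethylamine to the methylidene trione F3, which 7 captures to give the filicinic–phloroglucinol dimer F4. Heating F4 (2.2 equiv) with 10 then passes through 11, the three-ring Mannich base F5 and its quinone methide F6, and delivers 17 directly.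

Step 5. The second coupling at ring C may stall at the crowded ring carbon, and the liberated amine may promote bridge migration during long heating. The fallback swaps the roles of the partners, so that ring C enters as the unhindered nucleophile. It sets out from 9 and comes back at 14. The single free ring carbon of 9 is aminomethylated (aq. CH2O, aq. Me2NH, EtOH) to give the dimer Mannich base F7. Warming F7 (2.1 equiv) with 7 (1 equiv) in dioxane generates the ring B quinone methide F8, which is trapped first by 7 to give the three-ring compound A–B–C F9 and then by the remaining free carbon of F9 to give 14.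

Step 3. The quinone methide may be captured by dimer 9 at its remaining free carbon, or by the Mannich base itself through ipso attack, so that ring A units are lost to over-coupled or self-condensed material. The fallback builds the chain from the middle outwards and introduces ring A last as a nucleophile with one free carbon only. It sets out from 10 and 7 and comes back at 14. Compound 10 is warmed in dioxane with a large excess of 7: loss of dimethylamine gives 11, capture by 7 gives the two-ring Mannich base F10, a second elimination gives its quinone methide F11, and a second capture gives the three-ring compound B–C–D F12. Twofold Mannich reaction at the two free end carbons (aq. CH2O, aq. Me2NH, EtOH) gives the trimer bis-Mannich base F13. Warming F13 with 3 (2.2 equiv) then runs through the end-ring quinone methide F14, the four-ring Mannich base F15 and its quinone methide F16 to 14.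

Further compounds
F1 | step 6 | 2-butanoyl-3,5-dihydroxy-6,6-dimethylcyclohexa-2,4-dien-1-one (butyrylfilicinic acid) | CCCC(=O)C1=C(O)C=C(O)C(C)(C)C1=O
F2 | step 6 | 2-butanoyl-4-[(dimethylamino)methyl]-3,5-dihydroxy-6,6-dimethylcyclohexa-2,4-dien-1-one | CCCC(=O)C1=C(O)C(CN(C)C)=C(O)C(C)(C)C1=O
F3 | step 6 | 2-butanoyl-3-hydroxy-6,6-dimethyl-4-methylidenecyclohex-2-ene-1,5-dione | CCCC(=O)C1=C(O)C(=C)C(=O)C(C)(C)C1=O
F4 | step 6 | 2-butanoyl-4-[(3-butanoyl-2,4,6-trihydroxyphenyl)methyl]-3,5-dihydroxy-6,6-dimethylcyclohexa-2,4-dien-1-one | CCCC(=O)C1=C(O)C(Cc2c(O)cc(O)c(C(=O)CCC)c2O)=C(O)C(C)(C)C1=O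
F5 | step 6 | three-ring Mannich base: ring C with one CH2NMe2 arm and one CH2 bridge to ring B of F4 | CCCC(=O)c1c(O)c(CN(C)C)c(O)c(Cc2c(O)c(CC3=C(O)C(C)(C)C(=O)C(C(=O)CCC)=C3O)c(O)c(C(=O)CCC)c2O)c1O
F6 | step 6 | quinone methide of F5 (ring C as 6-methylidenecyclohexa-2,4-dien-1-one) | CCCC(=O)C1=C(O)C(Cc2c(O)c(CC3=C(O)C(C)(C)C(=O)C(C(=O)CCC)=C3O)c(O)c(C(=O)CCC)c2O)=C(O)C(=C)C1=O
F7 | step 5 | dimer A–B Mannich base: 9 with CH2NMe2 on the free carbon of ring B | CCCC(=O)c1c(O)c(C)c(O)c(Cc2c(O)c(CN(C)C)c(O)c(C(=O)CCC)c2O)c1O
F8 | step 5 | quinone methide of F7 (ring B as 6-methylidenecyclohexa-2,4-dien-1-one) | CCCC(=O)c1c(O)c(C)c(O)c(CC2=C(O)C(C(=O)CCC)=C(O)C(=C)C2=O)c1O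
F9 | step 5 | three-ring compound A–B–C with one free ring carbon on ring C | CCCC(=O)c1c(O)c(C)c(O)c(Cc2c(O)c(Cc3c(O)cc(O)c(C(=O)CCC)c3O)c(O)c(C(=O)CCC)c2O)c1O
F10 | step 3 | 1-[3-[(3-butanoyl-2,4,6-trihydroxyphenyl)methyl]-5-[(dimethylamino)methyl]-2,4,6-trihydroxyphenyl]butan-1-one | CCCC(=O)c1c(O)c(CN(C)C)c(O)c(Cc2c(O)cc(O)c(C(=O)CCC)c2O)c1O
F11 | step 3 | quinone methide of F10 | CCCC(=O)C1=C(O)C(Cc2c(O)cc(O)c(C(=O)CCC)c2O)=C(O)C(=C)C1=O
F12 | step 3 | three-ring compound B–C–D: central ring bridged at C3 and C5 to two butyrylphloroglucinol rings | CCCC(=O)c1c(O)cc(O)c(Cc2c(O)c(Cc3c(O)cc(O)c(C(=O)CCC)c3O)c(O)c(C(=O)CCC)c2O)c1O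
F13 | step 3 | trimer bis-Mannich base: F12 with CH2NMe2 on the free carbon of each end ring | CCCC(=O)c1c(O)c(CN(C)C)c(O)c(Cc2c(O)c(Cc3c(O)c(CN(C)C)c(O)c(C(=O)CCC)c3O)c(O)c(C(=O)CCC)c2O)c1O
F14 | step 3 | quinone methide of F13 at one end ring | CCCC(=O)C1=C(O)C(Cc2c(O)c(Cc3c(O)c(CN(C)C)c(O)c(C(=O)CCC)c3O)c(O)c(C(=O)CCC)c2O)=C(O)C(=C)C1=O
F15 | step 3 | four-ring Mannich base A–B–C–D with CH2NMe2 left on ring D | CCCC(=O)c1c(O)c(C)c(O)c(Cc2c(O)c(Cc3c(O)c(Cc4c(O)c(CN(C)C)c(O)c(C(=O)CCC)c4O)c(O)c(C(=O)CCC)c3O)c(O)c(C(=O)CCC)c2O)c1O
F16 | step 3 | quinone methide of F15 at ring D | CCCC(=O)c1c(O)c(C)c(O)c(Cc2c(O)c(Cc3c(O)c(CC4=C(O)C(C(=O)CCC)=C(O)C(=C)C4=O)c(O)c(C(=O)CCC)c3O)c(O)c(C(=O)CCC)c2O)c1O
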